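**Plan**

1. Numbering used here: C1 = CMe2, C2 = CH2, C3 = CH–O, C4 = CH2, C5 = C(Me)–O, C6 = sp2 ring-fusion carbon (C1–C6 form carbocycle A); C7 = CH=, C8 = lactone C=O (butenolide B).
2. Retrosynthetic cuts, in order: the C3–O palmitate; the lactone O–C8 bond together with C5–CH3; then C3–C4 and C1–C6 of ring A in one stroke, leaving a C5 β,γ-unsaturated aldehyde and the silyl dienol ether of a C5 4-oxo-2-enoate.
3. Enabling feature: with C5 as a ketone, the C3 oxygen is an aldol oxygen across C3–C4. The quaternary C1 is bonded to C6, the β-carbon of the C6=C7–C8 enoate of ring B, so a tertiary radical at C1 (isopropenyl + H•) can add to C6 and C6=C7 can re-form by loss of H from C6.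
4. Forward order: ring A is closed first in one flask (Mukaiyama aldol, then cobalt-hydride radical cycloisomerisation, a formal (3+3) annulation); ring B follows by methyl addition to C5=O and lactonisation; the palmitate goes on last.
5. Stereochemistry: C3 comes from the catalyst-controlled aldol; C5 comes from equatorial attack of the methyl nucleophile, anti to the axial C1 methyl and cis to the equatorial C3 silyloxy group.

Key step: step 3

Remark: the three starting materials and all reagents are assumed to be commercial; the aldehyde from step 1 is used at once as a solution.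

**Step 1**
Reactants: 1 3-methylbut-3-en-1-ol
Product: 2 3-methylbut-3-enal
Conditions: Dess–Martin periodinane (1.1 equiv), pyridine, CH2Cl2, 0 °C
Reagents that add atoms: none
Why: Dess–Martin oxidation of the primary homoallylic alcohol under buffered, non-aqueous conditions should stop at the β,γ-unsaturated aldehyde without moving the double bond into conjugation.

**Step 2**
Reactants: 3 ethyl (2E)-4-oxopent-2-enoate
Product: 4 ethyl (2E)-4-[(triethylsilyl)oxy]penta-2,4-dienoate
Conditions: Et3SiOTf (1.1 equiv), Et3N (1.3 equiv), Et2O, 0 °C
Reagents that add atoms: triethylsilyl trifluoromethanesulfonate, CC[Si](CC)(CC)OS(=O)(=O)C(F)(F)F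
Why: Silyl enol ether formation by soft enolisation (silyl triflate and tertiary amine) should give one regioisomer, because the methyl group is the only enolisable position of 3.

**Step 3**
Reactants: 2 3-methylbut-3-enal (1.3 equiv); 4 ethyl (2E)-4-[(triethylsilyl)oxy]penta-2,4-dienoate
Product: 6 ethyl (2Z)-2-{(4S)-2,2-dimethyl-6-oxo-4-[(triethylsilyl)oxy]cyclohexylidene}acetate, via silyl aldol ether 5 (not isolated)
Conditions: stage a: (S)-2-butyl-4-(1H-indol-3-ylmethyl)-3-tosyl-1,3,2-oxazaborolidin-5-one (20 mol%), EtCN, −78 °C; stage b: same flask, solvent exchanged to benzene, Co(salen)Cl [salen = N,N′-bis(3,5-di-tert-butylsalicylidene)ethane-1,2-diaminate, trivalent cobalt] (5 mol%), PhSiH3 (10 mol%), 22 °C, argon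
Reagents that add atoms: none
Why: Proposed new method: a formal (3+3) annulation in one flask, in which a chiral-Lewis-acid Mukaiyama aldol (closest known type: oxazaborolidinone-catalysed aldol of 2-silyloxydienes and ketone enol silanes with aldehydes) joins the terminal CH2 of 4 to the formyl carbon of 2 with silyl transfer to oxygen, and a cobalt hydride then turns the isopropenyl group of 5 into a tertiary radical at C1 by hydrogen-atom transfer (closest known type: cobalt-salen/PhSiH3 hydrogen-atom-transfer cycloisomerisation of dienes). Ring A closes by 6-exo-trig attack of this nucleophilic radical on C6, and the α-ester radical at C7 returns the C6 hydrogen to divalent cobalt, which regenerates the hydride and leaves the conjugated exocyclic C6=C7 bond, so stage b is redox-neutral and catalytic in silane. The only new stereocentre, C3, is set in the aldol by the catalyst, which should leave the Re face of the bound aldehyde open and give the 6S carbinol of 5 (the enantiomeric catalyst is used if the facial sense proves opposite); C6 ends sp2 and C1 carries two identical methyl groups. In stage a the open-chain aldol must win over ring closure of the aldolate oxygen onto C7, which silyl capping of that oxygen should secure; in stage b the hydride must choose the electron-rich 1,1-disubstituted alkene, which it should because metal-hydride hydrogen-atom transfer to electron-poor enoates is slow. Closure must be 6-exo at C6 and not 7-endo at C7, which the kinetic exo preference and the ester (making C6 a Michael-type terminus) should secure. The Z geometry of 6 (ester syn to the ketone) should follow from the allylic strain an ester syn to the gem-dimethyl carbon would suffer.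

**Step 4**
Reactants: 6 ethyl (2Z)-2-{(4S)-2,2-dimethyl-6-oxo-4-[(triethylsilyl)oxy]cyclohexylidene}acetate
Product: 9 (−)-loliolide [(6S,7aR)-6-hydroxy-4,4,7a-trimethyl-5,6,7,7a-tetrahydro-1-benzofuran-2(4H)-one], via bromomagnesium alkoxide 7 (not isolated), via O-triethylsilyl-loliolide 8 (not isolated)
Conditions: MeMgBr (1.3 equiv), CeCl3 (1.5 equiv), THF, −78 °C; then 1 M HCl, THF, 22 °C
Reagents that add atoms: methylmagnesium bromide, C[Mg]Br
Why: Organocerium 1,2-addition to the enolisable conjugated ketone, then lactonisation and acidic desilylation: with the C3 silyloxy group equatorial the axial C1 methyl blocks axial approach to C5, so the methyl group should enter equatorially, cis to the C3 oxygen (7aR), and the alkoxide 7 should close onto the Z-ester to give butenolide 8, which aqueous acid desilylates to 9.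

**Step 5**
Reactants: 9 (−)-loliolide; 10 hexadecanoyl chloride (1.2 equiv)
Product: 11 (6S,7aR)-4,4,7a-trimethyl-2-oxo-2,4,5,6,7,7a-hexahydro-1-benzofuran-6-yl hexadecanoate [(−)-3-O-palmitoylloliolide]
Conditions: Et3N (1.5 equiv), DMAP (0.1 equiv), CH2Cl2, 0 to 22 °C
Reagents that add atoms: none
Why: DMAP-catalysed acylation of the hindered axial secondary alcohol with the acid chloride should give the ester with retention at C3, since no bond to the stereocentre is broken.

**Compound list**

1 | 3-methylbut-3-en-1-ol | CC(=C)CCO | starting material
2 | 3-methylbut-3-enal | CC(=C)CC=O | intermediate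
3 | ethyl (2E)-4-oxopent-2-enoate | CCOC(=O)/C=C/C(C)=O | starting material
4 | ethyl (2E)-4-[(triethylsilyl)oxy]penta-2,4-dienoate | CCOC(=O)/C=C/C(=C)O[Si](CC)(CC)CC | intermediate
5 | ethyl (2E,6S)-8-methyl-4-oxo-6-[(triethylsilyl)oxy]nona-2,8-dienoate (not isolated) | CC[Si](CC)(CC)O[C@H](CC(=O)/C=C/C(=O)OCC)CC(C)=C | intermediate
6 | ethyl (2Z)-2-{(4S)-2,2-dimethyl-6-oxo-4-[(triethylsilyl)oxy]cyclohexylidene}acetate | CC[Si](CC)(CC)O[C@H]1CC(C)(C)/C(=C/C(=O)OCC)C(=O)C1 | intermediate
7 | bromomagnesium alkoxide of ethyl (2Z)-2-{(4S,6R)-6-hydroxy-2,2,6-trimethyl-4-[(triethylsilyl)oxy]cyclohexylidene}acetate (not isolated) | CC[Si](CC)(CC)O[C@H]1CC(C)(C)/C(=C/C(=O)OCC)[C@](C)(O[Mg]Br)C1 | intermediate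
8 | (6S,7aR)-4,4,7a-trimethyl-6-[(triethylsilyl)oxy]-5,6,7,7a-tetrahydro-1-benzofuran-2(4H)-one (O-triethylsilyl-loliolide, not isolated) | CC[Si](CC)(CC)O[C@H]1CC(C)(C)C2=CC(=O)O[C@]2(C)C1 | intermediate
9 | (−)-loliolide, (6S,7aR)-6-hydroxy-4,4,7a-trimethyl-5,6,7,7a-tetrahydro-1-benzofuran-2(4H)-one | O[C@H]1CC(C)(C)C2=CC(=O)O[C@]2(C)C1 | intermediate
10 | hexadecanoyl chloride | CCCCCCCCCCCCCCCC(=O)Cl | starting material
11 | (6S,7aR)-4,4,7a-trimethyl-2-oxo-2,4,5,6,7,7a-hexahydro-1-benzofuran-6-yl hexadecanoate | CCCCCCCCCCCCCCCC(=O)O[C@H]1CC(C)(C)C2=CC(=O)O[C@]2(C)C1 | target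

Total step count: 5. Longest linear sequence: 4 steps (steps 2, 3, 4, 5).

**Steps most likely to fail**

Step 3 (proposed new method). In stage a the electron-poor dienol ether may add slowly, and the aldolate oxygen may close onto C7 instead of being silylated. In stage b, isomerisation of the isopropenyl group may outrun cyclisation, closure may go 7-endo at C7, or termination may be reductive instead of dehydrogenative. The fallback uses known chemistry only: the two bonds are made in separate steps and the ring-B double bond is restored later. It sets out from 2 and 4: the Mukaiyama aldol alone is worked up and 5 is isolated. Reductive hydrogen-atom-transfer radical cyclisation of 5 (Fe(acac)3, PhSiH3, EtOH, 60 °C; Giese-type) should give ethyl 2-{(4S)-2,2-dimethyl-6-oxo-4-[(triethylsilyl)oxy]cyclohexyl}acetate F1, as a mixture at the ring carbon that carries the side chain. MeMgBr/CeCl3 as in step 4, with neutral work-up, should give the saturated lactone (6S,7aR)-4,4,7a-trimethyl-6-[(triethylsilyl)oxy]hexahydro-1-benzofuran-2(3H)-one F2, as a mixture at C3a, which is of no consequence because that centre becomes sp2. Palladium-catalysed α,β-dehydrogenation of its zinc enolate (Zn(TMP)2 with TMP = 2,2,6,6-tetramethylpiperidide, diethyl allyl phosphate, [Pd(allyl)Cl]2, THF, 60 °C) removes the hydrogens at C6 and C7 and comes back to the route at 8, which the acid work-up of step 4 converts into 9.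

Step 4. The methyl nucleophile may add in conjugate fashion at C7 or attack the ester; the ketone may be enolised toward C4 with loss of the β-silyloxy group; approach from the axial face would give the C5 epimer; any E-isomer of 6 cannot lactonise. The fallback masks the ester as a carboxylate. It sets out from 6: LiOH (THF/H2O, 0 °C) should give (2Z)-2-{(4S)-2,2-dimethyl-6-oxo-4-[(triethylsilyl)oxy]cyclohexylidene}acetic acid F3, in equilibrium with its ring-closed hydroxybutenolide form. The lithium carboxylate is inert to organometallics and disfavours conjugate addition, so MeLi/CeCl3 (3 equiv, THF, −78 °C) should add only at C5. Acidification (1 M HCl) closes the lactone, coming back to the route at 8, and the same acid converts 8 into 9.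

Step 2. The doubly activated alkene of 3 may undergo amine addition and oligomerise under the silylation conditions, and the dienol ether may hydrolyse on isolation. The fallback avoids any silyl dienol ether by a boron aldol. It sets out from 3 and 2: 3 is enolised with the enantiomer of B-chlorodiisopinocampheylborane that directs addition to the Re face of the aldehyde (Et3N, Et2O, −78 °C), 2 is added, and non-oxidative work-up (diethanolamine) should give ethyl (2E,6S)-6-hydroxy-8-methyl-4-oxonona-2,8-dienoate F4. Immediate silylation (Et3SiOTf, 2,6-lutidine, CH2Cl2, −78 °C) comes back to the route at 5, which is taken into stage b of step 3.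

**Further compounds**

F1 | step 3 | ethyl 2-{(4S)-2,2-dimethyl-6-oxo-4-[(triethylsilyl)oxy]cyclohexyl}acetate (mixture at ring C1) | CC[Si](CC)(CC)O[C@H]1CC(C)(C)C(CC(=O)OCC)C(=O)C1
F2 | step 3 | (6S,7aR)-4,4,7a-trimethyl-6-[(triethylsilyl)oxy]hexahydro-1-benzofuran-2(3H)-one (mixture at C3a) | CC[Si](CC)(CC)O[C@H]1CC(C)(C)C2CC(=O)O[C@]2(C)C1
F3 | step 4 | (2Z)-2-{(4S)-2,2-dimethyl-6-oxo-4-[(triethylsilyl)oxy]cyclohexylidene}acetic acid | CC[Si](CC)(CC)O[C@H]1CC(C)(C)/C(=C/C(=O)O)C(=O)C1
F4 | step 2 | ethyl (2E,6S)-6-hydroxy-8-methyl-4-oxonona-2,8-dienoate | O[C@H](CC(=O)/C=C/C(=O)OCC)CC(C)=C
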